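Ring B (C1–C2–C1'–C7'–C8'–C8–C7) is read as a six-membered spiro ketone ring enlarged by one atom, C8, whose neighbours are the oxygen-bearing C7 and the methine C8'. Taking C8 out gives a spiro-tetralone, closed at C1'–C2 by a reliable oxidative phenol–arene coupling. Forward, dibromocarbene adds across C7=C8' of a silyl enol ether and the shared cyclopropane bond breaks. This one operation makes C7–C8 and C8–C8', creates ring B and leaves bromine on C8 of an enone, from which both methyl groups follow. The precursor is the tert-butyldimethylsilyl enol ether of the spiro-tetralone, dienone ring C already in place.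

Key step: step 6

Remarks on the chemistry (one line each)
- Configuration: the target is (7R,8S,8'R); around ring B the C8' and C8 methyl groups are trans and the C8 methyl and C7 hydroxyl are trans; C1' is not a stereocentre because the two arms of ring C are identical.
- Assumption: the sense of induction of the copper–phosphoramidite catalyst in step 8 is carried over from simple cycloalkenones; if a first run shows the opposite sense, the mirror-image ligand is used.
- Coupling substrate: a free C7 ketone deactivates C2, and a free C7 alcohol would close a five-membered spiro ether on C1' ahead of the arene, so C7 passes through step 4 as a dioxolane, which also saves a reduction and a re-oxidation.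
- End game: hydride cannot be expected to spare C4'=O, and it should reach C7 from the outer face of ring B to give the 7-epimer; steps 9 and 10 therefore reduce both carbonyls, re-oxidise C4' alone and invert C7 with an oxygen nucleophile.

Step 1
Reactants: 1 3',4',5'-trimethoxyacetophenone; 2 syringaldehyde (4-hydroxy-3,5-dimethoxybenzaldehyde)
Product: 3 (E)-3-(4-hydroxy-3,5-dimethoxyphenyl)-1-(3,4,5-trimethoxyphenyl)prop-2-en-1-one (chalcone)
Conditions: HCl (g), EtOH, 0 °C to rt
Reagents that add atoms: none
Why: Acid-catalysed Claisen–Schmidt condensation, in which the enol of 1 adds to the protonated aldehyde and loss of water gives the conjugated E-enone; acid is preferred because base would convert 2 into an unreactive phenoxide.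

Step 2
Reactants: 3 chalcone
Product: 4 3-(4-hydroxy-3,5-dimethoxyphenyl)-1-(3,4,5-trimethoxyphenyl)propan-1-one (dihydrochalcone)
Conditions: H2 (1 atm), Pd/C, EtOAc, rt
Reagents that add atoms: none
Why: Heterogeneous catalytic hydrogenation saturates the enone C=C far faster than it attacks the electron-rich aryl ketone in a neutral solvent.

Step 3
Reactants: 4 dihydrochalcone
Product: 5 4-{2-[2-(3,4,5-trimethoxyphenyl)-1,3-dioxolan-2-yl]ethyl}-2,6-dimethoxyphenol (phenol ketal)
Conditions: HOCH2CH2OH, HC(OEt)3, p-TsOH (cat.), CH2Cl2, rt to 40 °C
Reagents that add atoms: ethylene glycol, OCCO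
Why: Acid-catalysed ketalisation driven by the orthoformate as water scavenger at low temperature, which avoids cyclodehydration to an indene and gives a C7 group that neither deactivates C2 nor carries an O–H.

Step 4
Reactants: 5 phenol ketal
Product: 7 spiro-tetralone (six-membered ring C1–C7(=O)–C8'H2–C7'H2–C1'–C2 spiro-joined at C1' to the 3',5'-dimethoxycyclohexa-2',5'-dien-4'-one ring C; ring A 3,4,5-trimethoxy), via spiro ketal 6 (not isolated)
Conditions: PhI(OAc)2, NaHCO3, CF3CH2OH, −20 to 0 °C; concentrate; 1 M HCl (cat.), THF, rt
Reagents that add atoms: water, O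
Why: Hypervalent-iodine oxidative dearomatisation (intramolecular phenol–arene coupling): the aryloxyiodane ionises in the fluoroalcohol, C2 (para to the C5 and ortho to the C3 methoxy group) attacks C1' through a six-membered transition state, and dilute acid then hydrolyses the very labile aryl ketal well below the acidity needed for a dienone–phenol shift.

Step 5
Reactants: 7 spiro-tetralone
Product: 8 tert-butyldimethylsilyl enol ether of 7 (C7(OTBS)=C8'H; ring C dienone unchanged)
Conditions: TBSOTf, Et3N, CH2Cl2, 0 °C
Reagents that add atoms: tert-butyldimethylsilyl triflate, CC(C)(C)[Si](C)(C)OS(=O)(=O)C(F)(F)F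
Why: Soft enolisation with a silyl triflate and an amine reaches the only enolisable position (C8'H2) without strong base near ring C, and the bulky silyl group makes 8 stable to chromatography and to tert-butoxide.

Step 6
Reactants: 8 silyl enol ether; 9 bromoform
Product: 11 ring B 2-bromo-enone (seven-membered ring with C7=O and C8(Br)=C8'H; ring C dienone unchanged), via siloxy-dibromocyclopropane 10 (not isolated)
Conditions: CHBr3 (excess), KOtBu (portionwise), toluene, −30 to 0 °C; pH 7 quench; crude, Bu4NF, AcOH, THF, 0 °C
Reagents that add atoms: bromoform 9, BrC(Br)Br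
Why: KOtBu deprotonates bromoform, the tribromomethyl anion loses bromide, and the electrophilic singlet dibromocarbene adds in a concerted [2+1] manner to the most electron-rich alkene of 8, the C7=C8' silyl enol ether, which forms C7–C8 and C8–C8' in 10. Fluoride then frees the C7 oxide, whose lone pair pushes open the fused C7–C8' bond in a disrotatory two-electron opening while the endo bromide leaves, so that C8 becomes a ring member as C8(Br)=C8'H next to the C7 ketone. This is the established dihalocarbene ring enlargement of cyclic silyl enol ethers to 2-halo-enones, well used on 1-tetralone enol ethers. Ring B is thus closed not end to end but by enlargement: a cis-fused three-membered ring is built on the six-membered ring and the bond they share is cleaved. No stereocentre remains, since the two of racemic 10 become sp2 carbons and C1' carries two identical ring C arms. The step needs chemoselectivity for C7=C8' over the ring C alkenes, which the C4' carbonyl (draining those alkenes) and their neopentyl position next to C1' secure, and it needs one direction of opening, which the oxygen on C7 fixes, while excess bromoform consumes the base and the bulky silyl group keeps 10 closed until the quench so that 11 never meets KOtBu.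

Step 7
Reactants: 11 2-bromo-enone
Product: 12 ring B 2-methyl-enone (C7=O and C8(CH3)=C8'H)
Conditions: Me4Sn, Pd2(dba)3 (cat.), AsPh3, CuI (cat.), NMP, 60 °C
Reagents that add atoms: tetramethylstannane, C[Sn](C)(C)C
Why: Stille coupling: zerovalent palladium inserts into the activated C8–Br bond, and copper-assisted methyl transfer from tin and reductive elimination follow under neutral conditions that leave both unsaturated ketones untouched.

Step 8
Reactants: 12 2-methyl-enone
Product: 15 (8S,8'R)-trans-dimethyl ketone (C7=O; C8 and C8' methyl groups trans), via methylzinc enolate 13 (not isolated), via cis-dimethyl ketone 14 (not isolated)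
Conditions: Me2Zn, Cu(OTf)2 (5 mol %), (R,S,S)-phosphoramidite from (R)-BINOL and bis[(S)-1-phenylethyl]amine (10 mol %), toluene, −20 to 0 °C; 1 M HCl quench; crude, DBU, toluene, rt
Reagents that add atoms: dimethylzinc, C[Zn]C
Why: Copper-catalysed asymmetric conjugate addition of a dialkylzinc to an α-substituted cyclic enone, in which the chiral copper–phosphoramidite complex delivers methyl to one face of C8' (R), Me2Zn does not add to C=O groups, ring C is spared because its β-carbons are enol-ether-like and neopentyl, and DBU then equilibrates the epimerisable C8 to the 8S isomer with both methyl groups pseudo-equatorial (residual 14 can be separated and re-equilibrated).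

Step 9
Reactants: 15 trans-dimethyl ketone
Product: 17 (7S,8S,8'R)-alcohol (7-epimer of the target; C7 hydroxyl cis to the C8 methyl; ring C dienone restored), via C4',C7-diol 16 (not isolated)
Conditions: iBu2AlH, CH2Cl2, −78 to −20 °C; aq. potassium sodium tartrate; crude, MnO2, CH2Cl2, rt
Reagents that add atoms: none
Why: 1,2-Reduction with an aluminium hydride followed by selective allylic oxidation: both carbonyls are reduced on purpose, hydride reaches C7 from the outer face because the inner face looks across ring B at C1' and the ring C arm beneath it (sets 7S), and MnO2 returns only the doubly allylic C4' carbinol to the dienone because the hindered C7–H bond lies close to the plane of ring A.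

Step 10
Reactants: 17 (7S,8S,8'R)-alcohol
Product: 19 target (7R,8S,8'R)-alcohol CNP0288561.1, via 7R 4-nitrobenzoate 18 (not isolated)
Conditions: 4-O2NC6H4CO2H, PPh3, DIAD, toluene, 0 °C to rt; crude, K2CO3 (cat.), MeOH, 0 °C
Reagents that add atoms: 4-nitrobenzoic acid, O=C(O)c1ccc(cc1)[N+](=O)[O-]
Why: Mitsunobu inversion followed by transesterification: the carboxylate displaces the oxyphosphonium group from the open outer face, anti to the C8 methyl (any ionised pathway should be captured from that face as well), which turns 7S into 7R, and catalytic methoxide removes the activated ester without risk to C8, which is no longer epimerisable.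

Compound list
1 | 3',4',5'-trimethoxyacetophenone | CC(=O)c1cc(OC)c(OC)c(OC)c1 | starting material
2 | syringaldehyde | COc1cc(C=O)cc(OC)c1O | starting material
3 | (E)-chalcone | COc1cc(/C=C/C(=O)c2cc(OC)c(OC)c(OC)c2)cc(OC)c1O | intermediate
4 | dihydrochalcone | COc1cc(CCC(=O)c2cc(OC)c(OC)c(OC)c2)cc(OC)c1O | intermediate
5 | phenol ketal (C7 dioxolane) | COc1cc(CCC2(OCCO2)c3cc(OC)c(OC)c(OC)c3)cc(OC)c1O | intermediate
6 | spiro ketal (C7 dioxolane of 7) | COC1=CC2(C=C(OC)C1=O)CCC3(OCCO3)c1cc(OC)c(OC)c(OC)c12 | intermediate
7 | spiro-tetralone | COC1=CC2(C=C(OC)C1=O)CCC(=O)c1cc(OC)c(OC)c(OC)c12 | intermediate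
8 | TBS enol ether of 7 (C7=C8') | COC1=CC2(C=C(OC)C1=O)CC=C(O[Si](C)(C)C(C)(C)C)c1cc(OC)c(OC)c(OC)c12 | intermediate
9 | bromoform | BrC(Br)Br | starting material
10 | siloxy-dibromocyclopropane (racemic, cis-fused at C7/C8') | COC1=CC2(C=C(OC)C1=O)CC3C(Br)(Br)C3(O[Si](C)(C)C(C)(C)C)c1cc(OC)c(OC)c(OC)c12 | intermediate
11 | ring B 2-bromo-enone | COC1=CC2(C=C(OC)C1=O)CC=C(Br)C(=O)c1cc(OC)c(OC)c(OC)c12 | intermediate
12 | ring B 2-methyl-enone | COC1=CC2(C=C(OC)C1=O)CC=C(C)C(=O)c1cc(OC)c(OC)c(OC)c12 | intermediate
13 | (8'R)-methylzinc enolate | COC1=CC2(C=C(OC)C1=O)C[C@@H](C)C(C)=C(O[Zn]C)c1cc(OC)c(OC)c(OC)c12 | intermediate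
14 | (8R,8'R)-cis-dimethyl ketone | COC1=CC2(C=C(OC)C1=O)C[C@@H](C)[C@@H](C)C(=O)c1cc(OC)c(OC)c(OC)c12 | intermediate
15 | (8S,8'R)-trans-dimethyl ketone | COC1=CC2(C=C(OC)C1=O)C[C@@H](C)[C@H](C)C(=O)c1cc(OC)c(OC)c(OC)c12 | intermediate
16 | (7S,8S,8'R)-C4',C7-diol (C4' epimers, of no consequence) | COC1=CC2(C=C(OC)C1O)C[C@@H](C)[C@H](C)[C@H](O)c1cc(OC)c(OC)c(OC)c12 | intermediate
17 | (7S,8S,8'R)-alcohol (7-epimer of the target) | COC1=CC2(C=C(OC)C1=O)C[C@@H](C)[C@H](C)[C@H](O)c1cc(OC)c(OC)c(OC)c12 | intermediate
18 | (7R,8S,8'R)-4-nitrobenzoate | COC1=CC2(C=C(OC)C1=O)C[C@@H](C)[C@H](C)[C@@H](OC(=O)c3ccc(cc3)[N+](=O)[O-])c1cc(OC)c(OC)c(OC)c12 | intermediate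
19 | CNP0288561.1, (7R,8S,8'R) | COC1=CC2(C=C(OC)C1=O)C[C@@H](C)[C@H](C)[C@@H](O)c1cc(OC)c(OC)c(OC)c12 | target

Total step count: 10. Longest linear sequence: 10 steps (from 1 or 2).

Steps most likely to fail

Step 6. tert-Butoxide or the tribromomethyl anion may attack the ring C carbonyl. The silyl group may be lost before the carbene arrives. The cyclopropane may also open early, so that the bromo-enone is exposed to base. The fallback sets out from 8 and returns at 12; it keeps the one-carbon insertion but uses no base and no dihalocarbene. A Furukawa-type Simmons–Smith cyclopropanation (Et2Zn, CH2I2, CH2Cl2) of 8 should give the halogen-free siloxycyclopropane F1. FeCl3 in DMF cleaves its fused C7–C8' bond by one-electron oxidation (the oxidative siloxycyclopropane ring enlargement) to the ring-enlarged β-chloro ketone F2. NaOAc in MeOH eliminates HCl to the unsubstituted ring B enone F3, and I2 with pyridine gives the 2-iodo-enone F4. F4 takes the place of 11 in the Stille methylation of step 7 and delivers 12.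

Step 8. Methyl transfer from zinc to an α-substituted, electron-rich aryl enone may be sluggish, facial selectivity may be poor, or equilibration at C8 may stay incomplete. The fallback sets out from 11 and returns at 15; it reverses the order of the two methylations so that the asymmetric addition meets a more electrophilic acceptor. The copper–phosphoramidite catalysed addition of Me2Zn is run on the 2-bromo-enone 11 itself, with styrene as radical trap; 2-halo-cycloalkenones are a known substrate class for this reaction. It should give the (8'R)-α-bromo-β-methyl ketone F5 as C8 epimers. Me2CuLi (Et2O, −78 °C) followed by MeI then replaces bromine by methyl on the face away from the C8' methyl, and a short DBU treatment completes the conversion to 15.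

Step 10. The oxyphosphonium group may be lost together with the antiperiplanar C8–H to give the C7=C8 styrene, or displacement may fail at the hindered benzylic centre. The fallback sets out from 17 and returns at 19; it replaces the bimolecular inversion by a stereoconvergent ionisation. An Appel reaction (PPh3, CCl4, CH2Cl2) converts 17 into the C7 benzylic chloride F6, whose C7 configuration is immaterial. Ag2CO3 in aqueous acetone then ionises F6 under neutral conditions, and water should capture the ring A stabilised cation from the open outer face to give 19 directly.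

Further compounds
F1 | step 6 | siloxycyclopropane (racemic, cis-fused, no halogen) | COC1=CC2(C=C(OC)C1=O)CC3CC3(O[Si](C)(C)C(C)(C)C)c1cc(OC)c(OC)c(OC)c12
F2 | step 6 | ring B β-chloro ketone (Cl on C8', racemic) | COC1=CC2(C=C(OC)C1=O)CC(Cl)CC(=O)c1cc(OC)c(OC)c(OC)c12
F3 | step 6 | unsubstituted ring B enone (C8H=C8'H) | COC1=CC2(C=C(OC)C1=O)CC=CC(=O)c1cc(OC)c(OC)c(OC)c12
F4 | step 6 | ring B 2-iodo-enone | COC1=CC2(C=C(OC)C1=O)CC=C(I)C(=O)c1cc(OC)c(OC)c(OC)c12
F5 | step 8 | (8'R)-α-bromo-β-methyl ketone (C8 epimers) | COC1=CC2(C=C(OC)C1=O)C[C@@H](C)C(Br)C(=O)c1cc(OC)c(OC)c(OC)c12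
F6 | step 10 | (8S,8'R)-C7 benzylic chloride (C7 undefined) | COC1=CC2(C=C(OC)C1=O)C[C@@H](C)[C@H](C)C(Cl)c1cc(OC)c(OC)c(OC)c12
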